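The 1,2-dioxolane is cut at its O2–C3 bond: C3 is the β-carbon of the acetic acid arm, so the ring is the retron of an intramolecular peroxide oxa-Michael addition. In one operation the key step closes the dioxolane, creates the quaternary C3 centre under the influence of C5 and completes the carboxyl side chain. Its precursor is an acyclic δ-hydroperoxy β-methyl enoate. The tertiary C5 hydroperoxide comes from invertive perhydrolysis of an oxetane made from a Sharpless epoxide, and the side-chain methyl centre is set earlier by a copper-catalysed conjugate addition.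

Key step: step 18

Atom labels used below: dioxolane O1–O2–C3–C4–C5 (C3 carries the acetic acid arm, C5 the long chain); C2′ is the methyl-bearing carbon of the chain.

Remark (assumption): the copper/Tol-BINAP catalyst is taken to give the 3R ester from the E enoate with the (R)-ligand; if the sense of induction is the opposite, the antipodal ligand is used.

Step 1
Reactants: 1 cyclooctene
Product: 3 methyl 8-oxooctanoate, via 8-hydroperoxy-8-methoxyoctanal 2 (not isolated)
Conditions: O3, CH2Cl2/MeOH, NaHCO3, −78 °C; then Ac2O, Et3N, CH2Cl2, 0 °C to rt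
Reagents that add atoms: ozone [O-][O+]=O; methanol CO
Why: Criegee ozonolysis in methanol should trap the carbonyl oxide as the methoxy hydroperoxide 2 beside a free aldehyde, and acetylation with base-induced fragmentation should turn that terminus into the methyl ester, so the two ends of the C8 chain are differentiated in one flask.

Step 2
Reactants: 3 methyl 8-oxooctanoate; 4 diethyl [(2E)-3-phenylprop-2-en-1-yl]phosphonate
Product: 5 methyl (8E,10E)-11-phenylundeca-8,10-dienoate
Conditions: 4, LiN(SiMe3)2, THF, −78 °C; then 3, −78 °C to rt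
Reagents that add atoms: none
Why: Horner–Wadsworth–Emmons olefination of the aldehyde with the lithiated allylic phosphonate should build the phenyl-capped diene with E geometry at the new C8=C9 bond, while the ester is untouched at low temperature.

Step 3
Reactants: 5 methyl (8E,10E)-11-phenylundeca-8,10-dienoate
Product: 6 (8E,10E)-11-phenylundeca-8,10-dienal
Conditions: i-Bu2AlH (1.1 equiv), CH2Cl2, −78 °C; then MeOH, aq. KNaC4H4O6
Reagents that add atoms: none
Why: Partial hydride reduction of the methyl ester at −78 °C should stop at the aluminium hemiacetal, which releases the aldehyde on work-up.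

Step 4
Reactants: 6 (8E,10E)-11-phenylundeca-8,10-dienal; 7 methyl 2-(triphenyl-λ5-phosphanylidene)acetate
Product: 8 methyl (2E,10E,12E)-13-phenyltrideca-2,10,12-trienoate
Conditions: CH2Cl2, rt
Reagents that add atoms: none
Why: Wittig olefination with the stabilised ylide should give the E enoate that serves as the acceptor for the next step.

Step 5
Reactants: 8 methyl (2E,10E,12E)-13-phenyltrideca-2,10,12-trienoate
Product: 9 methyl (3R,10E,12E)-3-methyl-13-phenyltrideca-10,12-dienoate
Conditions: CuI (2 mol %), (R)-Tol-BINAP (3 mol %), MeMgBr, t-BuOMe, −20 °C; aq. NH4Cl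
Reagents that add atoms: methylmagnesium bromide C[Mg]Br
Why: Copper-catalysed asymmetric conjugate addition of the methyl Grignard reagent, in which the chiral bisphosphine on copper selects the enoate face, should set the side-chain methyl stereocentre (future C2′, R) by catalyst control.

Step 6
Reactants: 9 methyl (3R,10E,12E)-3-methyl-13-phenyltrideca-10,12-dienoate
Product: 10 (3R,10E,12E)-3-methyl-13-phenyltrideca-10,12-dienal
Conditions: i-Bu2AlH (1.1 equiv), CH2Cl2, −78 °C; then MeOH, aq. KNaC4H4O6
Reagents that add atoms: none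
Why: Partial hydride reduction of the ester at −78 °C should again stop at the aldehyde stage, and the β-stereocentre cannot epimerise.

Step 7
Reactants: 10 (3R,10E,12E)-3-methyl-13-phenyltrideca-10,12-dienal
Product: 11 (4R,11E,13E)-4-methyl-14-phenyltetradeca-11,13-dien-1-yne
Conditions: dimethyl (1-diazo-2-oxopropyl)phosphonate, K2CO3, MeOH, 0 °C to rt
Reagents that add atoms: dimethyl (1-diazo-2-oxopropyl)phosphonate CC(=O)C(=[N+]=[N-])P(=O)(OC)OC
Why: Seyferth–Gilbert homologation in the Ohira–Bestmann variant should convert the aldehyde into the terminal alkyne under mild basic conditions.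

Step 8
Reactants: 11 (4R,11E,13E)-4-methyl-14-phenyltetradeca-11,13-dien-1-yne
Product: 14 (2E,5R,12E,14E)-3,5-dimethyl-15-phenylpentadeca-2,12,14-trien-1-ol, via alkenyldimethylalane 12 (not isolated), via lithium alkenylaluminate 13 (not isolated)
Conditions: Me3Al (2.5 equiv), Cp2ZrCl2 (0.2 equiv), CH2Cl2, 0 °C to rt; then n-BuLi, THF, −78 °C; then (CH2O)n, −78 °C to rt; aq. KNaC4H4O6
Reagents that add atoms: trimethylaluminium C[Al](C)C; formaldehyde (from paraformaldehyde) C=O; n-butyllithium [Li]CCCC (its atoms stay only in 13)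
Why: Negishi zirconium-catalysed methylalumination adds methyl and aluminium syn across the alkyne with methyl at the internal carbon, and hydroxymethylation of the derived aluminate occurs with retention, so the E trisubstituted allylic alcohol should form as a single alkene isomer.

Step 9
Reactants: 14 (2E,5R,12E,14E)-3,5-dimethyl-15-phenylpentadeca-2,12,14-trien-1-ol
Product: 15 [(2S,3S)-3-methyl-3-[(2R,9E,11E)-2-methyl-12-phenyldodeca-9,11-dien-1-yl]oxiran-2-yl]methanol
Conditions: Ti(OiPr)4 (10 mol %), L-(+)-diethyl tartrate (12 mol %), t-BuOOH, 4 Å molecular sieves, CH2Cl2, −20 °C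
Reagents that add atoms: tert-butyl hydroperoxide CC(C)(C)OO
Why: Sharpless asymmetric epoxidation with the L-(+)-tartrate ligand delivers oxygen to one face of the allylic alcohol regardless of the remote methyl centre and should give the (2S,3S)-epoxide, which fixes the C–O bond at the future C5 by reagent control.

Step 10
Reactants: 15 [(2S,3S)-3-methyl-3-[(2R,9E,11E)-2-methyl-12-phenyldodeca-9,11-dien-1-yl]oxiran-2-yl]methanol
Product: 16 (3S,5R,12E,14E)-3,5-dimethyl-15-phenylpentadeca-12,14-diene-1,3-diol
Conditions: NaAlH2(OCH2CH2OMe)2 (2 equiv), THF, 0 °C; then aq. KNaC4H4O6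
Reagents that add atoms: none
Why: Hydroxyl-directed reductive opening of the 2,3-epoxy alcohol, with intramolecular hydride delivery from the alkoxy-bound aluminium to C2, should give the 1,3-diol and leave the tertiary C–O bond untouched.

Step 11
Reactants: 16 (3S,5R,12E,14E)-3,5-dimethyl-15-phenylpentadeca-12,14-diene-1,3-diol
Product: 17 (3S,5R,12E,14E)-3-hydroxy-3,5-dimethyl-15-phenylpentadeca-12,14-dienal
Conditions: TEMPO (10 mol %), PhI(OAc)2, CH2Cl2, rt
Reagents that add atoms: none
Why: Oxoammonium (TEMPO) oxidation with PhI(OAc)2 as terminal oxidant is selective for the primary alcohol and should give the β-hydroxy aldehyde without touching the tertiary alcohol or the diene.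

Step 12
Reactants: 17 (3S,5R,12E,14E)-3-hydroxy-3,5-dimethyl-15-phenylpentadeca-12,14-dienal
Product: 18 (4S,6R,13E,15E)-4,6-dimethyl-16-phenylhexadeca-13,15-diene-2,4-diol (both C2 epimers)
Conditions: MeMgBr (3 equiv), THF, −78 to 0 °C; aq. NH4Cl
Reagents that add atoms: methylmagnesium bromide C[Mg]Br
Why: Grignard 1,2-addition to the aldehyde should give the secondary alcohol as a mixture of C2 epimers, which does not matter because this carbon becomes the ketone later.

Step 13
Reactants: 18 (4S,6R,13E,15E)-4,6-dimethyl-16-phenylhexadeca-13,15-diene-2,4-diol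
Product: 20 (2S)-2,4-dimethyl-2-[(2R,9E,11E)-2-methyl-12-phenyldodeca-9,11-dien-1-yl]oxetane (both C4 epimers), via secondary mesylate 19 (not isolated)
Conditions: MsCl (1.1 equiv), Et3N, CH2Cl2, −20 °C; then KOtBu, THF, 0 °C to rt
Reagents that add atoms: methanesulfonyl chloride CS(=O)(=O)Cl (its atoms stay only in 19)
Why: Selective sulfonylation of the secondary alcohol followed by intramolecular Williamson etherification (4-exo-tet) by the tertiary alkoxide should close the oxetane with retention at the tertiary carbon, whose C–O bond is not involved.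

Step 14
Reactants: 20 (2S)-2,4-dimethyl-2-[(2R,9E,11E)-2-methyl-12-phenyldodeca-9,11-dien-1-yl]oxetane
Product: 21 (4R,6R,13E,15E)-4-hydroperoxy-4,6-dimethyl-16-phenylhexadeca-13,15-dien-2-ol (both C2 epimers)
Conditions: anhydrous H2O2 in Et2O (excess), Me3SiOTf (0.2 equiv), −78 to 0 °C
Reagents that add atoms: hydrogen peroxide OO
Why: Lewis-acid-promoted perhydrolysis of the oxetane, in which H2O2 attacks the activated ring at the tertiary carbon from the side opposite to the departing oxygen (borderline SN2 opening), should give the tertiary hydroperoxide with inversion and so set the future C5 as R.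

Step 15
Reactants: 21 (4R,6R,13E,15E)-4-hydroperoxy-4,6-dimethyl-16-phenylhexadeca-13,15-dien-2-ol
Product: 22 (4R,6R,13E,15E)-4-[(2-methoxypropan-2-yl)peroxy]-4,6-dimethyl-16-phenylhexadeca-13,15-dien-2-ol
Conditions: 2-methoxypropene (1.2 equiv), pyridinium p-toluenesulfonate (cat.), CH2Cl2, 0 °C
Reagents that add atoms: 2-methoxypropene COC(C)=C
Why: Acid-catalysed addition of the hydroperoxide, the better nucleophile, to the enol ether should protect it selectively as the base-stable monoperoxyketal and leave the secondary alcohol free.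

Step 16
Reactants: 22 (4R,6R,13E,15E)-4-[(2-methoxypropan-2-yl)peroxy]-4,6-dimethyl-16-phenylhexadeca-13,15-dien-2-ol
Product: 23 (4R,6R,13E,15E)-4-[(2-methoxypropan-2-yl)peroxy]-4,6-dimethyl-16-phenylhexadeca-13,15-dien-2-one
Conditions: Dess–Martin periodinane, pyridine, CH2Cl2, 0 °C to rt
Reagents that add atoms: none
Why: Dess–Martin oxidation of the secondary alcohol under pyridine buffering should give the methyl ketone, both C2 epimers converging, without harm to the peroxyketal.

Step 17
Reactants: 23 (4R,6R,13E,15E)-4-[(2-methoxypropan-2-yl)peroxy]-4,6-dimethyl-16-phenylhexadeca-13,15-dien-2-one; 24 ethyl 2-(trimethylsilyl)acetate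
Product: 25 ethyl (5R,7R,14E,16E)-5-[(2-methoxypropan-2-yl)peroxy]-3,5,7-trimethyl-17-phenylheptadeca-2,14,16-trienoate (2E/2Z mixture)
Conditions: 24, LiN(i-Pr)2, THF, −78 °C; then 23, −78 to 0 °C
Reagents that add atoms: none
Why: Peterson olefination, addition of the lithium enolate of the α-silyl ester to the ketone at −78 °C followed by loss of silanolate, should give the β-methyl enoate as an E/Z mixture, which is acceptable because both isomers lead to the same ring-closure products.

Step 18
Reactants: 25 ethyl (5R,7R,14E,16E)-5-[(2-methoxypropan-2-yl)peroxy]-3,5,7-trimethyl-17-phenylheptadeca-2,14,16-trienoate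
Product: 27 ethyl 2-[(3R,5R)-3,5-dimethyl-5-[(2R,9E,11E)-2-methyl-12-phenyldodeca-9,11-dien-1-yl]-1,2-dioxolan-3-yl]acetate, via hydroperoxy enoate 26 (not isolated)
Conditions: AcOH/THF/H2O (4:2:1), rt; evaporate; then Et2NH (0.3 equiv), CF3CH2OH, rt
Reagents that add atoms: none
Why: Aqueous acetic acid cleaves the monoperoxyketal to the free hydroperoxide 26; diethylamine in trifluoroethanol then generates a low concentration of the peroxy anion, which adds to C3, the β-carbon of the enoate, and the ester enolate is protonated at once by the fluorinated alcohol, so that its collapse onto the O–O bond (epoxide formation) is suppressed. The closest known reaction type is the amine-mediated intramolecular conjugate addition of hydroperoxides to α,β-unsaturated esters used to make 1,2-dioxanes and 1,2-dioxolanes. The dioxolane closes in a 5-exo-trig mode through the O2–C3 bond. C5 is not touched, and C3 is set by 1,3-induction from C5 in an envelope transition state in which the two methyl groups take the converging pseudoaxial sites and the β-branched C5 chain and the forming acetate arm take the diverging pseudoequatorial ones, which leads to the cis-dimethyl (3R,5R) ring. The step needs conjugate addition to win over enolate attack on the peroxide and needs facial selectivity at C3; the first is secured by the protic, weakly basic medium, while the second rests only on the size difference between methyl and the branched chain at C5 and is expected to be modest, so the (3S,5R) epimer is removed by chromatography.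

Step 19
Reactants: 27 ethyl 2-[(3R,5R)-3,5-dimethyl-5-[(2R,9E,11E)-2-methyl-12-phenyldodeca-9,11-dien-1-yl]-1,2-dioxolan-3-yl]acetate
Product: 28 2-[(3R,5R)-3,5-dimethyl-5-[(2R,9E,11E)-2-methyl-12-phenyldodeca-9,11-dien-1-yl]-1,2-dioxolan-3-yl]acetic acid (CNP0196394.3)
Conditions: LiOH·H2O, THF/H2O, 0 °C to rt; then 1 M HCl to pH 3
Reagents that add atoms: lithium hydroxide [Li+].[OH-]
Why: Saponification by hydroxide attack at the acyl carbon should give the acid without opening the ring, since the fully substituted dioxolane has no hydrogen on its peroxide-bearing carbons.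

Compound list

1 | (Z)-cyclooctene | C1CC/C=C\CCC1 | starting material
2 | 8-hydroperoxy-8-methoxyoctanal | COC(OO)CCCCCCC=O | intermediate
3 | methyl 8-oxooctanoate | COC(=O)CCCCCCC=O | intermediate
4 | diethyl [(2E)-3-phenylprop-2-en-1-yl]phosphonate | CCOP(=O)(OCC)C/C=C/c1ccccc1 | starting material
5 | methyl (8E,10E)-11-phenylundeca-8,10-dienoate | COC(=O)CCCCCC/C=C/C=C/c1ccccc1 | intermediate
6 | (8E,10E)-11-phenylundeca-8,10-dienal | O=CCCCCCC/C=C/C=C/c1ccccc1 | intermediate
7 | methyl 2-(triphenyl-λ5-phosphanylidene)acetate | COC(=O)C=P(c1ccccc1)(c1ccccc1)c1ccccc1 | starting material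
8 | methyl (2E,10E,12E)-13-phenyltrideca-2,10,12-trienoate | COC(=O)/C=C/CCCCCC/C=C/C=C/c1ccccc1 | intermediate
9 | methyl (3R,10E,12E)-3-methyl-13-phenyltrideca-10,12-dienoate | C[C@H](CCCCCC/C=C/C=C/c1ccccc1)CC(=O)OC | intermediate
10 | (3R,10E,12E)-3-methyl-13-phenyltrideca-10,12-dienal | C[C@H](CCCCCC/C=C/C=C/c1ccccc1)CC=O | intermediate
11 | (4R,11E,13E)-4-methyl-14-phenyltetradeca-11,13-dien-1-yne | C[C@H](CCCCCC/C=C/C=C/c1ccccc1)CC#C | intermediate
12 | [(1E,4R,11E,13E)-2,4-dimethyl-14-phenyltetradeca-1,11,13-trien-1-yl]dimethylalane | C[C@H](CCCCCC/C=C/C=C/c1ccccc1)C/C(C)=C/[Al](C)C | intermediate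
13 | lithium butyl[(1E,4R,11E,13E)-2,4-dimethyl-14-phenyltetradeca-1,11,13-trien-1-yl]dimethylaluminate | [Li+].C[C@H](CCCCCC/C=C/C=C/c1ccccc1)C/C(C)=C/[Al-](C)(C)CCCC | intermediate
14 | (2E,5R,12E,14E)-3,5-dimethyl-15-phenylpentadeca-2,12,14-trien-1-ol | C[C@H](CCCCCC/C=C/C=C/c1ccccc1)C/C(C)=C/CO | intermediate
15 | [(2S,3S)-3-methyl-3-[(2R,9E,11E)-2-methyl-12-phenyldodeca-9,11-dien-1-yl]oxiran-2-yl]methanol | C[C@H](CCCCCC/C=C/C=C/c1ccccc1)C[C@]1(C)O[C@H]1CO | intermediate
16 | (3S,5R,12E,14E)-3,5-dimethyl-15-phenylpentadeca-12,14-diene-1,3-diol | C[C@H](CCCCCC/C=C/C=C/c1ccccc1)C[C@](C)(O)CCO | intermediate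
17 | (3S,5R,12E,14E)-3-hydroxy-3,5-dimethyl-15-phenylpentadeca-12,14-dienal | C[C@H](CCCCCC/C=C/C=C/c1ccccc1)C[C@](C)(O)CC=O | intermediate
18 | (4S,6R,13E,15E)-4,6-dimethyl-16-phenylhexadeca-13,15-diene-2,4-diol (both C2 epimers) | C[C@H](CCCCCC/C=C/C=C/c1ccccc1)C[C@](C)(O)CC(C)O | intermediate
19 | (4S,6R,13E,15E)-4-hydroxy-4,6-dimethyl-16-phenylhexadeca-13,15-dien-2-yl methanesulfonate (both C2 epimers) | C[C@H](CCCCCC/C=C/C=C/c1ccccc1)C[C@](C)(O)CC(C)OS(C)(=O)=O | intermediate
20 | (2S)-2,4-dimethyl-2-[(2R,9E,11E)-2-methyl-12-phenyldodeca-9,11-dien-1-yl]oxetane (both C4 epimers) | C[C@H](CCCCCC/C=C/C=C/c1ccccc1)C[C@@]1(C)CC(C)O1 | intermediate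
21 | (4R,6R,13E,15E)-4-hydroperoxy-4,6-dimethyl-16-phenylhexadeca-13,15-dien-2-ol (both C2 epimers) | C[C@H](CCCCCC/C=C/C=C/c1ccccc1)C[C@](OO)(C)CC(C)O | intermediate
22 | (4R,6R,13E,15E)-4-[(2-methoxypropan-2-yl)peroxy]-4,6-dimethyl-16-phenylhexadeca-13,15-dien-2-ol (both C2 epimers) | C[C@H](CCCCCC/C=C/C=C/c1ccccc1)C[C@](OOC(C)(C)OC)(C)CC(C)O | intermediate
23 | (4R,6R,13E,15E)-4-[(2-methoxypropan-2-yl)peroxy]-4,6-dimethyl-16-phenylhexadeca-13,15-dien-2-one | C[C@H](CCCCCC/C=C/C=C/c1ccccc1)C[C@](OOC(C)(C)OC)(C)CC(C)=O | intermediate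
24 | ethyl 2-(trimethylsilyl)acetate | CCOC(=O)C[Si](C)(C)C | starting material
25 | ethyl (5R,7R,14E,16E)-5-[(2-methoxypropan-2-yl)peroxy]-3,5,7-trimethyl-17-phenylheptadeca-2,14,16-trienoate (2E/2Z mixture) | C[C@H](CCCCCC/C=C/C=C/c1ccccc1)C[C@](OOC(C)(C)OC)(C)CC(C)=CC(=O)OCC | intermediate
26 | ethyl (5R,7R,14E,16E)-5-hydroperoxy-3,5,7-trimethyl-17-phenylheptadeca-2,14,16-trienoate (2E/2Z mixture) | C[C@H](CCCCCC/C=C/C=C/c1ccccc1)C[C@](OO)(C)CC(C)=CC(=O)OCC | intermediate
27 | ethyl 2-[(3R,5R)-3,5-dimethyl-5-[(2R,9E,11E)-2-methyl-12-phenyldodeca-9,11-dien-1-yl]-1,2-dioxolan-3-yl]acetate | C[C@H](CCCCCC/C=C/C=C/c1ccccc1)C[C@]1(C)C[C@](C)(CC(=O)OCC)OO1 | intermediate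
28 | 2-[(3R,5R)-3,5-dimethyl-5-[(2R,9E,11E)-2-methyl-12-phenyldodeca-9,11-dien-1-yl]-1,2-dioxolan-3-yl]acetic acid | C[C@H](CCCCCC/C=C/C=C/c1ccccc1)C[C@]1(C)C[C@](C)(CC(=O)O)OO1 | target

Total step count: 19. Longest linear sequence: 19 steps (from cyclooctene 1 to 28).

Steps most likely to fail

Step 18 (key step). The ring closure may show little facial selectivity at C3, because the only control element is the size difference between the two C5 substituents. The peroxy enolate may also collapse to an epoxy ester. The fallback forms the C3–CH2 bond after ring closure instead of adding the peroxide to the enoate. It sets out from ketone 23. Pyridinium p-toluenesulfonate in methanol should remove the peroxyketal and convert the liberated hydroperoxy ketone into the cyclic methyl peroxyketal, the 3-methoxy-1,2-dioxolane F1; the O2–C3 bond then forms by ketalisation. TiCl4 and 1-ethoxy-1-(trimethylsilyloxy)ethene in CH2Cl2 at −78 °C should then ionise C3 and alkylate it there. This returns the route to ester 27, again with chromatographic removal of the C3 epimer.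

Step 14. Ionisation of the tertiary ring carbon ahead of nucleophilic attack would erode the configuration at C5. Opening at the secondary ring carbon would give the regioisomeric hydroperoxide, and the cis/trans oxetane mixture may react unevenly. The fallback uses an oxetane that has no secondary ring carbon and introduces the C3 methyl group after the peroxide. It sets out from diol 16. Tosylation of the primary alcohol (TsCl, pyridine) gives the primary tosylate F2, and KOtBu closes it to the 2,2-disubstituted oxetane F3. Perhydrolysis (H2O2, Me3SiOTf, Et2O) can then occur only at the tertiary carbon and gives the hydroperoxy alcohol F4. 2-Methoxypropene with pyridinium p-toluenesulfonate gives the peroxyketal alcohol F5, and Dess–Martin oxidation gives the peroxyketal aldehyde F6. Chemoselective methyl addition with MeTi(OiPr)3 in THF at −40 °C returns the route to alcohol 22.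

Step 5. Conjugate addition of the methyl Grignard reagent to the oxo ester may be slow, with competing 1,2-addition and reduced enantioselectivity. The fallback changes the acceptor class to a thioester. It sets out from aldehyde 6. Wittig olefination with S-ethyl 2-(triphenyl-λ5-phosphanylidene)ethanethioate gives the thioenoate F7. MeMgBr with CuBr·SMe2 and a Josiphos ligand in t-BuOMe at −75 °C should add cleanly to this more electrophilic acceptor to give the 3R thioester F8. Reduction with i-Bu2AlH at −78 °C rejoins the route at aldehyde 10.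

Further compounds

F1 | step 18 | (5R)-3-methoxy-3,5-dimethyl-5-[(2R,9E,11E)-2-methyl-12-phenyldodeca-9,11-dien-1-yl]-1,2-dioxolane (both C3 epimers) | C[C@H](CCCCCC/C=C/C=C/c1ccccc1)C[C@]1(C)CC(C)(OC)OO1
F2 | step 14 | (3S,5R,12E,14E)-3-hydroxy-3,5-dimethyl-15-phenylpentadeca-12,14-dien-1-yl 4-methylbenzenesulfonate | C[C@H](CCCCCC/C=C/C=C/c1ccccc1)C[C@](C)(O)CCOS(=O)(=O)c1ccc(C)cc1
F3 | step 14 | (2S)-2-methyl-2-[(2R,9E,11E)-2-methyl-12-phenyldodeca-9,11-dien-1-yl]oxetane | C[C@H](CCCCCC/C=C/C=C/c1ccccc1)C[C@@]1(C)CCO1
F4 | step 14 | (3R,5R,12E,14E)-3-hydroperoxy-3,5-dimethyl-15-phenylpentadeca-12,14-dien-1-ol | C[C@H](CCCCCC/C=C/C=C/c1ccccc1)C[C@](OO)(C)CCO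
F5 | step 14 | (3R,5R,12E,14E)-3-[(2-methoxypropan-2-yl)peroxy]-3,5-dimethyl-15-phenylpentadeca-12,14-dien-1-ol | C[C@H](CCCCCC/C=C/C=C/c1ccccc1)C[C@](OOC(C)(C)OC)(C)CCO
F6 | step 14 | (3R,5R,12E,14E)-3-[(2-methoxypropan-2-yl)peroxy]-3,5-dimethyl-15-phenylpentadeca-12,14-dienal | C[C@H](CCCCCC/C=C/C=C/c1ccccc1)C[C@](OOC(C)(C)OC)(C)CC=O
F7 | step 5 | S-ethyl (2E,10E,12E)-13-phenyltrideca-2,10,12-trienethioate | CCSC(=O)/C=C/CCCCCC/C=C/C=C/c1ccccc1
F8 | step 5 | S-ethyl (3R,10E,12E)-3-methyl-13-phenyltrideca-10,12-dienethioate | C[C@H](CCCCCC/C=C/C=C/c1ccccc1)CC(=O)SCC
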